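**Retrosynthetic overview**

- Side chain last: the (Z)-trisubstituted enoate is made on the finished core by a Still–Gennari olefination of 2-oxoethyl acetate with a C3 phosphonopropanoate, which comes from acylation of the free C3 alcohol.
- Core: the dihydrofuran ring (ring B) is cut at O1–C2 and at C3a–C3, leading back to 1-(2,4-dihydroxy-5-iodophenyl)ethanone (ring A) and an (E)-1-alkoxy-3-methylbuta-1,3-diene made from 3-methylbut-2-enal.
- One palladium-catalysed operation joins the two: aryl transfer to the oxygen-bearing diene terminus (C3a–C3), then capture of the resulting η3-allyl by the ortho phenol (O1–C2); it closes ring B and sets C3 (chiral ligand) and C2 (trans to C3).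
- Enabling feature: in ring B, C2 carries the isopropenyl group, so C2–C(CH3)=CH2 is a latent η3-allyl terminus; C3 is an oxygenated benzylic carbon that maps onto an enol-ether carbon; O1 and C3a are ortho atoms of ring A (a phenol oxygen and a carbon that can carry iodine).
- Ring order: ring A is present from the start; ring B is the only ring formed (step 3).

Key step: step 3

Remark: the sense of induction of BINAP in step 3 cannot be predicted with confidence, so the ligand antipode that delivers the (2R,3S) series is to be used; the ethyl ester of the Still–Gennari propanoate reagent and 1-chloroethyl ethyl ether are taken as commercial.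

**Route**

Step 1
Reactants: 1 1-(2,4-dihydroxyphenyl)ethan-1-one
Product: 2 1-(2,4-dihydroxy-5-iodophenyl)ethan-1-one
Conditions: ICl (1.0 equiv), AcOH, rt
Reagents that add atoms: iodine monochloride, ClI
Why: Electrophilic aromatic iodination should take place at C5, which is ortho to the free 4-hydroxyl and para to the hydrogen-bonded 2-hydroxyl and is less hindered than C3 between the two oxygens.

Step 2
Reactants: 3 3-methylbut-2-enal
Product: 5 (1E)-1-(1-ethoxyethoxy)-3-methylbuta-1,3-diene, via potassium dienolate 4 (not isolated)
Conditions: KN(SiMe3)2 (1.05 equiv), THF, −78 °C; then CH3CHClOEt (1.1 equiv), −78 to 0 °C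
Reagents that add atoms: 1-chloroethyl ethyl ether, CCOC(C)Cl
Why: γ-Deprotonation of the enal gives the extended potassium enolate, whose oxygen is alkylated by the hard α-chloro ether (enolate O-alkylation), and the (E) enol geometry follows from the s-trans conformation of the enal.

Step 3
Reactants: 2 1-(2,4-dihydroxy-5-iodophenyl)ethan-1-one; 5 (1E)-1-(1-ethoxyethoxy)-3-methylbuta-1,3-diene
Product: 6 1-[(2R,3S)-3-(1-ethoxyethoxy)-6-hydroxy-2-(prop-1-en-2-yl)-2,3-dihydro-1-benzofuran-5-yl]ethan-1-one
Conditions: Pd2(dba)3 (2.5 mol %), BINAP (6 mol %, antipode chosen for the (2R,3S) series), Ag2CO3 (1.1 equiv), 5 (2 equiv), 1,4-dioxane, 70 °C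
Reagents that add atoms: none
Why: Proposed new method: a cationic Heck-type carbopalladation joined to an allylic etherification, whose closest known relatives are the Larock heteroannulation of o-iodophenols with 1,3-dienes (the same two bonds, but with aryl transfer to an unsubstituted diene terminus) and the α-arylation of enol ethers by cationic arylpalladium bisphosphine complexes. Oxidative addition of 2 to zerovalent palladium and iodide abstraction by silver give [ArPd(BINAP)]+, which binds the electron-rich enol-ether double bond of 5 and transfers the aryl group to the oxygen-bearing carbon, the diene carbon that best carries positive charge without becoming quaternary, so that C3a–C3 is formed and palladium is left on C2 as an η3-allyl over C2, the methyl-bearing carbon and the terminal CH2 (which also blocks β-hydride elimination). The ortho phenol oxygen then attacks the allyl terminus C2 in a 5-exo allylic substitution that forms O1–C2, closes the dihydrofuran ring, leaves the isopropenyl group and returns zerovalent palladium. C3 is set in the migratory insertion by enantioface selection of the enol ether by the chiral bisphosphine, as in asymmetric intermolecular Heck arylations of cyclic enol ethers. C2 is set in the ring closure: the allyl faces interconvert by η3–η1–η3 slippage at the unsubstituted CH2 terminus and the allyl aryl ether can re-ionise, so the 2,3-trans isomer, with the C3 alkoxy group and the isopropenyl group on opposite faces, should predominate. The step needs aryl transfer to the oxygenated rather than the CH2 terminus of the diene, which the cationic pathway (silver salt, bidentate ligand) is chosen to secure, five- over seven-membered closure, which ring size secures, and a C3 substituent that neither transmetallates nor leaves, which the acetal-type enol ether secures (an enol ester would be expelled by the para phenoxide and a silyl enol ether could transfer the dienolate to palladium).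

Step 4
Reactants: 6 1-[(2R,3S)-3-(1-ethoxyethoxy)-6-hydroxy-2-(prop-1-en-2-yl)-2,3-dihydro-1-benzofuran-5-yl]ethan-1-one
Product: 7 1-[(2R,3S)-3,6-dihydroxy-2-(prop-1-en-2-yl)-2,3-dihydro-1-benzofuran-5-yl]ethan-1-one
Conditions: PPTS (10 mol %), MeOH, rt
Reagents that add atoms: none
Why: Acid-catalysed acetal exchange with methanol removes the 1-ethoxyethyl group under conditions too mild to ionise the benzylic C3–O bond, so both stereocentres stay untouched.

Step 5
Reactants: 8 ethyl 2-[bis(2,2,2-trifluoroethoxy)phosphoryl]propanoate
Product: 9 2-[bis(2,2,2-trifluoroethoxy)phosphoryl]propanoic acid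
Conditions: Me3SnOH (3 equiv), 1,2-dichloroethane, 70 °C; aq. HCl work-up
Reagents that add atoms: trimethyltin hydroxide, C[Sn](C)(C)O
Why: Tin hydroxide-mediated ester hydrolysis is nearly neutral and should cleave the carboxylic ethyl ester without touching the electrophilic trifluoroethyl phosphonate esters.

Step 6
Reactants: 7 1-[(2R,3S)-3,6-dihydroxy-2-(prop-1-en-2-yl)-2,3-dihydro-1-benzofuran-5-yl]ethan-1-one; 9 2-[bis(2,2,2-trifluoroethoxy)phosphoryl]propanoic acid
Product: 10 (2R,3S)-5-acetyl-6-hydroxy-2-(prop-1-en-2-yl)-2,3-dihydro-1-benzofuran-3-yl 2-[bis(2,2,2-trifluoroethoxy)phosphoryl]propanoate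
Conditions: DCC (1.1 equiv), DMAP (5 mol %), CH2Cl2, 0 °C
Reagents that add atoms: none
Why: Steglich esterification should acylate the secondary C3 alcohol in preference to the C6 phenol, which is deactivated by its hydrogen bond to the ortho acetyl group, and it leaves the C3–O bond and hence the C3 configuration intact.

Step 7
Reactants: 11 (2Z)-but-2-ene-1,4-diyl diacetate
Product: 13 2-oxoethyl acetate, via secondary ozonide 12 (not isolated)
Conditions: O3, CH2Cl2, −78 °C; then Me2S, −78 °C to rt
Reagents that add atoms: ozone, [O-][O+]=O
Why: Ozonolysis with reductive work-up cleaves the symmetrical alkene into two equivalents of the aldehyde, which is used as a fresh solution.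

Step 8
Reactants: 10 (2R,3S)-5-acetyl-6-hydroxy-2-(prop-1-en-2-yl)-2,3-dihydro-1-benzofuran-3-yl 2-[bis(2,2,2-trifluoroethoxy)phosphoryl]propanoate; 13 2-oxoethyl acetate
Product: 15 (2R,3S)-5-acetyl-6-hydroxy-2-(prop-1-en-2-yl)-2,3-dihydro-1-benzofuran-3-yl (2Z)-4-(acetyloxy)-2-methylbut-2-enoate, via dipotassium salt 14 (not isolated)
Conditions: KN(SiMe3)2 (2.05 equiv), 18-crown-6 (5 equiv), THF, −78 °C; then 13 (1.5 equiv), −78 °C; AcOH quench at −78 °C
Reagents that add atoms: none
Why: Still–Gennari olefination: once phenol and phosphonate are both deprotonated, the electron-poor bis(trifluoroethyl) phosphonate under dissociating conditions collapses from the kinetic adduct to the (Z)-2-methyl enoate (ester carbonyl and acetoxymethyl cis), and the low temperature with a cold acidic quench is meant to keep the para phenoxide from expelling the C3 carboxylate.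

**Compound list**

1 | 1-(2,4-dihydroxyphenyl)ethan-1-one | CC(=O)c1ccc(O)cc1O | starting material
2 | 1-(2,4-dihydroxy-5-iodophenyl)ethan-1-one | CC(=O)c1cc(I)c(O)cc1O | intermediate
3 | 3-methylbut-2-enal | CC(C)=CC=O | starting material
4 | potassium (1E)-3-methylbuta-1,3-dien-1-olate | [K+].[O-]/C=C/C(C)=C | intermediate
5 | (1E)-1-(1-ethoxyethoxy)-3-methylbuta-1,3-diene (racemic at the acetal carbon) | C=C(C)/C=C/OC(C)OCC | intermediate
6 | 1-[(2R,3S)-3-(1-ethoxyethoxy)-6-hydroxy-2-(prop-1-en-2-yl)-2,3-dihydro-1-benzofuran-5-yl]ethan-1-one (both epimers at the acetal carbon) | C=C(C)[C@H]1Oc2cc(O)c(C(C)=O)cc2[C@@H]1OC(C)OCC | intermediate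
7 | 1-[(2R,3S)-3,6-dihydroxy-2-(prop-1-en-2-yl)-2,3-dihydro-1-benzofuran-5-yl]ethan-1-one | C=C(C)[C@H]1Oc2cc(O)c(C(C)=O)cc2[C@@H]1O | intermediate
8 | ethyl 2-[bis(2,2,2-trifluoroethoxy)phosphoryl]propanoate (racemic) | CCOC(=O)C(C)P(=O)(OCC(F)(F)F)OCC(F)(F)F | starting material
9 | 2-[bis(2,2,2-trifluoroethoxy)phosphoryl]propanoic acid (racemic) | OC(=O)C(C)P(=O)(OCC(F)(F)F)OCC(F)(F)F | intermediate
10 | (2R,3S)-5-acetyl-6-hydroxy-2-(prop-1-en-2-yl)-2,3-dihydro-1-benzofuran-3-yl 2-[bis(2,2,2-trifluoroethoxy)phosphoryl]propanoate (both epimers at the phosphonate-bearing carbon) | C=C(C)[C@H]1Oc2cc(O)c(C(C)=O)cc2[C@@H]1OC(=O)C(C)P(=O)(OCC(F)(F)F)OCC(F)(F)F | intermediate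
11 | (2Z)-but-2-ene-1,4-diyl diacetate | CC(=O)OC/C=C\COC(C)=O | starting material
12 | (1,2,4-trioxolane-3,5-diyl)bis(methylene) diacetate (secondary ozonide, isomer mixture) | CC(=O)OCC1OOC(COC(C)=O)O1 | intermediate
13 | 2-oxoethyl acetate | CC(=O)OCC=O | intermediate
14 | dipotassium salt of 10 (C6 phenoxide and phosphonate carbanion) | [K+].[K+].C=C(C)[C@H]1Oc2cc([O-])c(C(C)=O)cc2[C@@H]1OC(=O)[C-](C)P(=O)(OCC(F)(F)F)OCC(F)(F)F | intermediate
15 | (2R,3S)-5-acetyl-6-hydroxy-2-(prop-1-en-2-yl)-2,3-dihydro-1-benzofuran-3-yl (2Z)-4-(acetyloxy)-2-methylbut-2-enoate | C=C(C)[C@H]1Oc2cc(O)c(C(C)=O)cc2[C@@H]1OC(=O)/C(C)=C\COC(C)=O | target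

Total step count: 8
Longest linear sequence: 5 steps (steps 1, 3, 4, 6 and 8)

**Steps most likely to fail**

Step 3 (Proposed new method). What may go wrong: aryl transfer to the terminal CH2 of the diene instead of the oxygen-bearing carbon (insertion with the wrong regiochemistry), β-hydride elimination to a simple Heck product before the ring closes, silver- or acid-induced loss of the acetal, or weak enantioface selection in the insertion. Fallback with known chemistry, setting out from 2 and coming back at 7: reductive carbonylation of 2 (Pd(OAc)2, dppp, CO, Et3SiH, Na2CO3, DMF) would give 5-acetyl-2,4-dihydroxybenzaldehyde F1. Sulfur-ylide annulation of F1 with 3-bromo-2-methylprop-1-ene under sulfide catalysis (enantiopure (2R,5R)-2,5-dimethylthiolane or its antipode, NaOH, t-BuOH–H2O) would then build the C2–C3 and O1–C2 bonds instead: the allylic sulfonium ylide adds to the aldehyde and the ortho phenoxide displaces the sulfonium group of the betaine, the established ylide route from salicylaldehydes to trans-2,3-dihydrobenzofuran-3-ols, to give 7 directly.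

Step 8. What may go wrong: the para phenoxide expels the C3 carboxylate (1,6-elimination to a quinone methide, then aromatisation to the benzofuran) before or after olefination, or the Z selectivity erodes. Fallback, setting out from 7 and 8 and coming back at 15: the olefination is moved away from the base-sensitive benzylic ester. Still–Gennari olefination of 8 with (tert-butyldimethylsilyloxy)acetaldehyde (KN(SiMe3)2, 18-crown-6, THF, −78 °C) would give ethyl (2Z)-4-{[tert-butyl(dimethyl)silyl]oxy}-2-methylbut-2-enoate F2, and LiOH hydrolysis would give (2Z)-4-{[tert-butyl(dimethyl)silyl]oxy}-2-methylbut-2-enoic acid F3. Yamaguchi esterification of 7 with F3 (2,4,6-trichlorobenzoyl chloride, Et3N, DMAP, toluene, 0 °C) would give the C3 (2Z)-4-silyloxy-2-methylbut-2-enoate of 7 F4. HF·pyridine in THF–pyridine followed by Ac2O in the same flask would pass through the C3 (2Z)-4-hydroxy-2-methylbut-2-enoate of 7 F5 to 15.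

Step 1. What may go wrong: iodination at C3 between the two oxygens or double iodination (poor site selectivity). Fallback, setting out from 1 and coming back at 2: bromination (Br2, AcOH), which is expected to be more selective for C5, would give 1-(5-bromo-2,4-dihydroxyphenyl)ethan-1-one F6, and a copper-catalysed aromatic Finkelstein exchange (CuI, NaI, trans-N,N′-dimethylcyclohexane-1,2-diamine, dioxane, 110 °C) would convert F6 into 2.

Further compounds
F1 | step 3 | 5-acetyl-2,4-dihydroxybenzaldehyde | CC(=O)c1cc(C=O)c(O)cc1O
F2 | step 8 | ethyl (2Z)-4-{[tert-butyl(dimethyl)silyl]oxy}-2-methylbut-2-enoate | CCOC(=O)/C(C)=C\CO[Si](C)(C)C(C)(C)C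
F3 | step 8 | (2Z)-4-{[tert-butyl(dimethyl)silyl]oxy}-2-methylbut-2-enoic acid | OC(=O)/C(C)=C\CO[Si](C)(C)C(C)(C)C
F4 | step 8 | (2R,3S)-5-acetyl-6-hydroxy-2-(prop-1-en-2-yl)-2,3-dihydro-1-benzofuran-3-yl (2Z)-4-{[tert-butyl(dimethyl)silyl]oxy}-2-methylbut-2-enoate | C=C(C)[C@H]1Oc2cc(O)c(C(C)=O)cc2[C@@H]1OC(=O)/C(C)=C\CO[Si](C)(C)C(C)(C)C
F5 | step 8 | (2R,3S)-5-acetyl-6-hydroxy-2-(prop-1-en-2-yl)-2,3-dihydro-1-benzofuran-3-yl (2Z)-4-hydroxy-2-methylbut-2-enoate | C=C(C)[C@H]1Oc2cc(O)c(C(C)=O)cc2[C@@H]1OC(=O)/C(C)=C\CO
F6 | step 1 | 1-(5-bromo-2,4-dihydroxyphenyl)ethan-1-one | CC(=O)c1cc(Br)c(O)cc1O
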